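**Assumption:** the target SMILES has no stereocentre. The methine carbon carries two identical indol-3-yl groups, so trisindolal is achiral, there is no enantiomer to select, and no asymmetric step is needed.

## Retrosynthetic overview
1. The obvious route, a 3-formylindole condensed with two indoles, is avoided. Instead the 2-formylindole ring is the last ring built, by a Madelung-type disconnection of N1–C2 and C2–C3.
2. The C2–CHO unit comes from ethyl diethoxyacetate. C3 comes from the benzylic carbanion of N-Boc-2-[2,2-bis(indol-3-yl)ethyl]aniline.
3. That aniline, the "indole trimer", is built from indole alone in two acid-mediated stages. Indole first dimerises to 2-(indol-3-yl)indoline. The indoline ring is then opened and the resulting cation is transferred to a third indole, which is the key strategy.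
4. Ring order: two indole rings are carried through intact. The pyrrole ring of the third is reduced to an indoline in step 1 and opened in step 2, where its old C2 becomes the methine carbon and its old C3 the benzylic CH2. A new pyrrole ring is closed around the ester carbonyl carbon (new C2) in steps 4–5.

## Route

**Step 1**
Reactants: 1, 1H-indole (two molecules)
Product: 2, 2-(1H-indol-3-yl)indoline ("indole dimer", racemic)
Conditions: dry HCl (g), Et2O, N2, 0 °C → rt (2·HCl precipitates and is filtered off); then cold aq NH3/EtOAc
Reagents that add atoms: 1H-indole (second molecule of 1), c1ccc2[nH]ccc2c1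
Why: This is acid-catalysed indole dimerisation (an aza-Friedel–Crafts/Mannich-type addition), in which the C3-protonated 3H-indolium ion is attacked at C2 by C3 of a second indole, and in an aprotic medium the insoluble indolinium chloride precipitates before it reacts further; the new indoline C2 stereocentre is racemic and becomes the achiral methine in step 2.

**Step 2**
Reactants: 2; 1, 1H-indole (1.1 equiv)
Product: 3, 2-[2,2-bis(1H-indol-3-yl)ethyl]aniline ("indole trimer")
Conditions: 1 M aq HCl–EtOH, N2, rt, 24–48 h (3·HCl precipitates); then aq NH3
Reagents that add atoms: 1H-indole, c1ccc2[nH]ccc2c1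
Why: This is ring-opening Friedel–Crafts alkylation, in which the protonated indoline N leaves as an aniline with push from the indol-3-yl group to give a 3-alkylidene-3H-indolium (azafulvenium) ion, C3 of the third indole traps that ion, and precipitation of the anilinium salt pulls the equilibrium forward; the former stereocentre now carries two identical indolyl groups and is achiral.

**Step 3**
Reactants: 3; 4, di-tert-butyl dicarbonate
Product: 5, tert-butyl N-{2-[2,2-bis(1H-indol-3-yl)ethyl]phenyl}carbamate
Conditions: Boc2O (1.1 equiv), THF, reflux, no DMAP
Reagents that add atoms: Boc2O, CC(C)(C)OC(=O)OC(=O)OC(C)(C)C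
Why: This is chemoselective carbamoylation, because only the aniline nitrogen is nucleophilic enough to react without DMAP or strong base and the indole N–H groups stay free.

**Step 4**
Reactants: 5; 6, ethyl 2,2-diethoxyacetate
Product: 7, tert-butyl N-{2-[1,1-bis(1H-indol-3-yl)-4,4-diethoxy-3-oxobutan-2-yl]phenyl}carbamate (racemic; in equilibrium with its ring-closed N-Boc-2-hydroxyindoline form; used crude)
Conditions: n-BuLi (3.0 equiv), THF, −78 °C; s-BuLi (1.5 equiv), −40 → −25 °C, 1 h; 6 (2 equiv), −78 °C; aq NH4Cl
Reagents that add atoms: ethyl diethoxyacetate, CCOC(OCC)C(=O)OCC
Why: This is carbamate-directed lateral (benzylic) lithiation of an N-Boc-2-alkylaniline followed by C-acylation (a modified Madelung indole synthesis), in which the three N–H sites become inert N-Li species (N-lithioindoles resist C2 metalation), the lithiated carbamate steers the fourth equivalent to the adjacent ArCH2, and the α,α-dialkoxy ester stops at the ketone through a chelated adduct and enolate; the new benzylic stereocentre is racemic and is erased in step 5.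

**Step 5**
Reactants: 7
Product: 8, tert-butyl 3-[bis(1H-indol-3-yl)methyl]-2-formyl-1H-indole-1-carboxylate
Conditions: 2 M aq HCl–THF (1:5), N2, rt, 1–3 h
Reagents that add atoms: water, O (it supplies the aldehyde oxygen)
Why: This is cyclodehydration, in which the carbamate N adds to the activated ketone and loss of water aromatises the ring, followed by acetal hydrolysis, and the order enforces itself because α-keto acetals hydrolyse slowly whereas the indol-2-yl acetal hydrolyses quickly, so the ring closes before a free aldehyde exists; Boc and the tris(indolyl)methane unit tolerate dilute acid at rt.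

**Step 6**
Reactants: 8
Product: 9, trisindolal, 3-[bis(1H-indol-3-yl)methyl]-1H-indole-2-carbaldehyde
Conditions: K2CO3 (1 equiv), MeOH, rt
Reagents that add atoms: none
Why: This is base-mediated methanolysis of an activated azolide-type carbamate (N-Boc on a 2-acylindole), which generates no t-Bu cation to alkylate the indoles and no acid to trigger retro-Friedel–Crafts cleavage; the aldehyde is non-enolisable.

## Compound list
1 | 1H-indole | c1ccc2[nH]ccc2c1 | starting material
2 | 2-(1H-indol-3-yl)indoline (racemic) | C1(Cc2ccccc2N1)c1c[nH]c2ccccc12 | intermediate
3 | 2-[2,2-bis(1H-indol-3-yl)ethyl]aniline | Nc1ccccc1CC(c1c[nH]c2ccccc12)c1c[nH]c2ccccc12 | intermediate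
4 | di-tert-butyl dicarbonate | CC(C)(C)OC(=O)OC(=O)OC(C)(C)C | starting material
5 | tert-butyl N-{2-[2,2-bis(1H-indol-3-yl)ethyl]phenyl}carbamate | CC(C)(C)OC(=O)Nc1ccccc1CC(c1c[nH]c2ccccc12)c1c[nH]c2ccccc12 | intermediate
6 | ethyl 2,2-diethoxyacetate | CCOC(OCC)C(=O)OCC | starting material
7 | tert-butyl N-{2-[1,1-bis(1H-indol-3-yl)-4,4-diethoxy-3-oxobutan-2-yl]phenyl}carbamate (racemic) | CCOC(OCC)C(=O)C(c1ccccc1NC(=O)OC(C)(C)C)C(c1c[nH]c2ccccc12)c1c[nH]c2ccccc12 | intermediate
8 | tert-butyl 3-[bis(1H-indol-3-yl)methyl]-2-formylindole-1-carboxylate | CC(C)(C)OC(=O)n1c(C=O)c(C(c2c[nH]c3ccccc23)c2c[nH]c3ccccc23)c2ccccc12 | intermediate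
9 | trisindolal (achiral) | O=Cc1[nH]c2ccccc2c1C(c1c[nH]c2ccccc12)c1c[nH]c2ccccc12 | target

## Summary
**Total steps:** 6. Steps 4 and 5 can be telescoped because 7 is used crude.
**Longest linear sequence:** 6.

**Steps most likely to fail**
1. **Step 4.** The benzylic site is hindered and secondary, and it sits on a tetra-anion. Ring ortho-lithiation or poor solubility may compete.
   Fallback: change the activating group. Convert 3 into the aryl isocyanide by N-formylation and then Burgess dehydration. Use isocyano-activated benzylic lithiation (LiTMP, −78 °C, Ito–Saegusa type, with extra base for the two indole N–H groups), acylate with 6 at −78 °C, then treat with dilute acid. The isocyanide goes to the formanilide, which closes and deformylates, so Boc is no longer needed.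
2. **Step 2.** In aqueous acid, dimer 2 is in equilibrium with indole, trimer and tetramer, so the yield of 3 may be moderate.
   Fallback: build 3 without any indole oligomerisation, which replaces steps 1 and 2. Bis-indolylate 2-nitrophenylacetaldehyde with two equivalents of indole under mild acid catalysis, then reduce the nitro group with H2 and Pd/C.
3. **Step 5.** The congested hemiaminal may dehydrate slowly. Acid-induced indole scrambling or cyclopenta[b]indole formation are also possible.
   Fallback: drop the keto-acetal. Quench the step 4 anion with DMF to give N-Boc-3-[bis(indol-3-yl)methyl]indole, in which only one of the three indoles carries Boc. Then install the aldehyde by Boc-directed C2 lithiation (n-BuLi for the two N–H groups, then LiTMP) and DMF. This gives 8 directly.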